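The product is the question here: how far left-handed product leads right-handed product in it, in spring and in summer.

| flask | left-handed substrate | right-handed substrate | partner | protic impurity | free catalyst | stray impurity | remark | time |
|---|---|---|---|---|---|---|---|---|
| red | 0.050 M | 0.050 M | 0.050 M | 0.015 M | 1.2 mM | 0.41 mM | run made earlier |  |
| ochre | 0.050 M | 0.050 M | 0.050 M | 0.015 M | 1.2 mM | 2.4 mM | run made earlier |  |
| spring | 0.050 M | 0.050 M | 0.0500 M | 0.0150 M | 1.2 mM | 0.74 mM |  | 5.0 d |
| summer | 0.050 M | 0.050 M | 0.0500 M | 0.0150 M | 1.2 mM | 3.0 mM |  | 5.0 d |

| run | time / d | left-handed product / % | right-handed product / % |
|---|---|---|---|
| red | 0.333 | 19 | 10 |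
| red | 0.833 | 25 | 13 |
| red | 1.67 | 23 | 16 |
| red | 2.50 | 25 | 11 |
| ochre | 0.625 | 3 | 2 |
| ochre | 1.25 | 0 | 1 |
| ochre | 2.08 | 2 | 1 |
| ochre | 2.50 | 3 | 4 |

(scatter of a reading: 2 percentage points)

* the winner by excess of left-handed product over right-handed product in the product; "neither" if no more than 2 percentage points parts them (spring / summer / neither)
* excess of left-handed product over right-handed product in the product at the end, spring
* excess of left-handed product over right-handed product in the product at the end, summer

- free catalyst is single-handed; left-handed substrate and right-handed substrate are mirror images of each other, charged as a racemate, each of them at the stated concentration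
- what was read earlier has a scatter of 2 percentage points, one standard deviation
- reactions considered so far: free catalyst + stray impurity -> spent catalyst; partner + free catalyst + left-handed substrate -> free catalyst + left-handed product; partner + protic impurity -> quenched reagent; 2 free catalyst <-> resting dimer; partner + free catalyst + right-handed substrate -> free catalyst + right-handed product
- an excess is below zero if the other one leads

Both products need the same catalyst and the same partner. Those cancel when you divide one rate by the other, so the ratio of rates is s times [left-handed substrate]/[right-handed substrate]. Here s is the selectivity factor.

Read it from red. Its last readings average 24.3% left-handed and 13.3% right-handed product, and each reading scatters by 2 percentage points. That is a total of 37.7% and an excess of 29.2%.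

A first answer takes s as the product ratio, 1.82. But red's left-handed substrate ran down further, so that figure is too low. Go round once more: divide by the ratio of the two substrates halfway down. This gives a reading of 2.09, with the scatter of red's readings in it. Carry this s, the ratio of the two rate constants, to the next flask.

Here is my own reckoning. Spring, like red, has less stray impurity than catalyst, so I expect spring to stop near red's total and near red's excess, 29.2%. Summer has more stray impurity than catalyst, like ochre, whose products averaged 4.00% together. Ochre's readings are too noisy to show an excess. But if summer turns over as little as ochre, I expect its substrates to stay near their charge, its product ratio to be s, and its excess to be s minus one over s plus one: 35.3%. That is more than I expect of spring, so I pick summer.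

The forecast picks spring. It gives 31% for spring (25% to 37%) and 15% for summer (−8% to 40%), saying of ochre: “That could be a selective burst (excess about 38%) or an unlisted racemic background”. We part on the order of the two flasks.

The flask gives summer: 25.3% in spring and 32.1% in summer.

    free catalyst + stray impurity → spent catalyst (k = 8190 M⁻¹ h⁻¹)
    partner + free catalyst + left-handed substrate → free catalyst + left-handed product (k = 6710 M⁻² h⁻¹)
    partner + protic impurity → quenched reagent (k = 2.54 M⁻¹ h⁻¹)
    2 free catalyst ⇌ resting dimer, settled at all times (K = 2500 M⁻¹)
    partner + free catalyst + right-handed substrate → free catalyst + right-handed product (k = 3430 M⁻² h⁻¹)

In spring at 0.211 d, left-handed substrate had a half-life of 0.78 d by its step and right-handed substrate 1.5 d, so the first half-life was about half the second. After 5.00 d, spring's partner stood at 0.00586% of its charge, with 25.1% left-handed and 35.1% right-handed substrate, as percent of both substrates charged. Carry s to spring's total of 39.8%, with red's excess put back: the product ratio is 1.81, an excess of 28.8%, beside the 25.3% found. In a neighbouring flask, spring with 0.0019 M of stray impurity, the total is 2.92%. There s gives a ratio of 2.07, an excess of 34.8%, and that flask gave 31.9%.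

(The earlier runs and the new flask were computed for an exercise; scatter was added.)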